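**Plan**

1. Retrosynthetic cuts: (i) the C6–O angelate ester and the C11=C13 methylene; (ii) the ether bond C4–O of the 1β,4β-oxygen bridge; (iii) C3=C4 (ring-closing metathesis) and C1–C2 (allylation) of ring A; (iv) the lactone O–C8 bond with the C9–O bond (epoxide) and C7–C11 (Claisen); (v) C5–C4 and C10–C1 (conjugate addition/aldol), back to a 4-silyloxycyclohexenone that becomes ring B.
2. Forward order: ring B is fully substituted first, then the γ-lactone is closed, then ring A (C1, then C3=C4), and the oxygen bridge is closed last; C13, desilylation and the angelate follow.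
3. Enabling feature: C1 (carrying the β-hydroxyl) and C4 lie 1,4 across ring A. In the boat of ring A the 1β-oxygen reaches the β-lobe of a tertiary C4 radical/cation made from the C3=C4 alkene, which closes the 7-oxabicyclo[2.2.1]heptane (rings O–C1–C10–C5–C4 and O–C1–C2–C3–C4).
4. Ring B is trans-fused to that bicycle (H-5α, CH3-10β). A closure that makes C1–C10/C4–C5 (furan Diels–Alder, carbonyl ylide) or passes through an sp2 C5 or C10 can only give the cis fusion, so C5 and C10 are fixed first and the bridge is closed at oxygen, irreversibly, by metal-hydride hydrogen-atom transfer.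
5. Stereochemistry: C6 from the (S)-enone; C5 and C10 by anti conjugate addition and anti aldol; C9β (Luche) relayed to C7 by the suprafacial Claisen shift; C8 and C9 by hydroxyl-directed α-epoxidation and trans-diaxial lactonisation; C1 by reagent-controlled allylation; C4 by the C1 tether.

Key step: step 12

Remark: atoms are numbered as in eudesmanes (ring A = C1–C5, C10; ring B = C5–C10; C11–C13 lactone carbons; C14 = methyl on C10; C15 = methyl on C4), and (S)-4-(tert-butyldimethylsilyloxy)cyclohex-2-en-1-one (1) is taken to be a commercial building block.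

**Step 1**
Reactants: 1 (S)-4-(tert-butyldimethylsilyloxy)cyclohex-2-en-1-one
Product: 2 (S)-4-(tert-butyldimethylsilyloxy)-2-iodocyclohex-2-en-1-one
Conditions: I2, pyridine, CH2Cl2, 0 °C to rt
Reagents that add atoms: iodine, II
Why: Amine-mediated α-iodination of the enone (Baylis–Hillman-type addition, iodination, elimination) should leave the γ-silyloxy stereocentre untouched.

**Step 2**
Reactants: 2 (S)-4-(tert-butyldimethylsilyloxy)-2-iodocyclohex-2-en-1-one
Product: 3 (S)-4-(tert-butyldimethylsilyloxy)-2-methylcyclohex-2-en-1-one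
Conditions: Me4Sn, Pd2(dba)3 (cat.), AsPh3, CuI, NMP, 60 °C
Reagents that add atoms: tetramethylstannane, C[Sn](C)(C)C
Why: Stille cross-coupling of the α-iodoenone installs the future C14 methyl under neutral conditions that should not eliminate the γ-silyloxy group.

**Step 3**
Reactants: 3 (S)-4-(tert-butyldimethylsilyloxy)-2-methylcyclohex-2-en-1-one
Product: 6 (2R,3S,4S)-4-(tert-butyldimethylsilyloxy)-2-methyl-3-(prop-1-en-2-yl)-2-[(triethylsilyloxy)methyl]cyclohexan-1-one, via magnesium enolate 4 (not isolated), via magnesium aldolate 5 (not isolated)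
Conditions: CH2=C(CH3)MgBr, CuBr·SMe2 (10 mol %), THF, −78 °C; HCHO (gas), −78 °C; TESOTf, 2,6-lutidine, −78 to 0 °C
Reagents that add atoms: isopropenylmagnesium bromide, C=C(C)[Mg]Br; formaldehyde, C=O; triethylsilyl trifluoromethanesulfonate, CC[Si](CC)(CC)OS(=O)(=O)C(F)(F)F
Why: Copper-catalysed conjugate addition should place the isopropenyl group anti to the γ-OTBS group (C5), the regiodefined enolate should then add formaldehyde anti to the new C5 substituent to give the C10 quaternary centre (aldol), and silylation in the flask prevents retro-aldol loss of formaldehyde.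

**Step 4**
Reactants: 6 (2R,3S,4S)-4-(tert-butyldimethylsilyloxy)-2-methyl-3-(prop-1-en-2-yl)-2-[(triethylsilyloxy)methyl]cyclohexan-1-one
Product: 8 (4S,5S,6R)-4-(tert-butyldimethylsilyloxy)-6-methyl-5-(prop-1-en-2-yl)-6-[(triethylsilyloxy)methyl]cyclohex-2-en-1-one, via silyl enol ether 7 (not isolated)
Conditions: LDA, TMSCl, THF, −78 °C; then Pd(OAc)2, MeCN, rt
Reagents that add atoms: none
Why: Saegusa–Ito dehydrogenation; only C8 carries α-hydrogens (C10 is quaternary), so the silyl enol ether and its palladium-mediated β-hydride elimination should give the C7=C8 enone regiospecifically.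

**Step 5**
Reactants: 8 (4S,5S,6R)-4-(tert-butyldimethylsilyloxy)-6-methyl-5-(prop-1-en-2-yl)-6-[(triethylsilyloxy)methyl]cyclohex-2-en-1-one
Product: 9 (1S,4S,5S,6R)-4-(tert-butyldimethylsilyloxy)-6-methyl-5-(prop-1-en-2-yl)-6-[(triethylsilyloxy)methyl]cyclohex-2-en-1-ol
Conditions: NaBH4, CeCl3·7H2O, MeOH, −78 °C
Reagents that add atoms: none
Why: Luche 1,2-reduction; in the half-chair with all other substituents equatorial the C10 methyl is pseudoaxial, so hydride should add to C9 from the opposite (α) face and give the 9β-alcohol, as in reductions of ketones next to an angular methyl.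

**Step 6**
Reactants: 9 (1S,4S,5S,6R)-4-(tert-butyldimethylsilyloxy)-6-methyl-5-(prop-1-en-2-yl)-6-[(triethylsilyloxy)methyl]cyclohex-2-en-1-ol
Product: 10 (1S,4S,5S,6R)-4-(tert-butyldimethylsilyloxy)-6-methyl-5-(prop-1-en-2-yl)-6-[(triethylsilyloxy)methyl]cyclohex-2-en-1-yl acetate
Conditions: Ac2O, Et3N, DMAP (cat.), CH2Cl2, rt
Reagents that add atoms: acetic anhydride, CC(=O)OC(C)=O
Why: DMAP-catalysed acetylation of the allylic alcohol provides the ester needed for the Claisen step.

**Step 7**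
Reactants: 10 (1S,4S,5S,6R)-4-(tert-butyldimethylsilyloxy)-6-methyl-5-(prop-1-en-2-yl)-6-[(triethylsilyloxy)methyl]cyclohex-2-en-1-yl acetate
Product: 13 2-[(1R,4R,5S,6S)-6-(tert-butyldimethylsilyloxy)-4-(hydroxymethyl)-4-methyl-5-(prop-1-en-2-yl)cyclohex-2-en-1-yl]acetic acid, via silyl ketene acetal 11 (not isolated), via trimethylsilyl ester 12 (not isolated)
Conditions: LDA, THF, −78 °C; TMSCl, Et3N; −78 to 60 °C; then 1 M HCl, THF, rt
Reagents that add atoms: none
Why: Ireland–Claisen rearrangement; the suprafacial [3,3] shift transfers the C9β–O chirality to the new C7β–C11 bond (trans to the 6α-OTBS group) and moves the alkene to C8=C9, and the acidic work-up should free the acid and the primary alcohol while the secondary TBS ether survives.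

**Step 8**
Reactants: 13 2-[(1R,4R,5S,6S)-6-(tert-butyldimethylsilyloxy)-4-(hydroxymethyl)-4-methyl-5-(prop-1-en-2-yl)cyclohex-2-en-1-yl]acetic acid
Product: 15 (3aR,4R,5S,6R,7S,7aS)-4-(tert-butyldimethylsilyloxy)-7-hydroxy-6-(hydroxymethyl)-6-methyl-5-(prop-1-en-2-yl)hexahydro-1-benzofuran-2(3H)-one, via epoxy acid 14 (not isolated)
Conditions: VO(acac)2 (5 mol %), tBuOOH, CH2Cl2, 0 °C to rt; then CSA (cat.)
Reagents that add atoms: tert-butyl hydroperoxide, CC(C)(C)OO
Why: Hydroxyl-directed vanadium-catalysed epoxidation; the C10 hydroxymethyl (α side) is homoallylic only to C8=C9 and should deliver oxygen to its α face while the more remote isopropenyl group stays intact, and the β-placed CH2CO2H then opens the epoxide at C8 with inversion (5-exo, trans-diaxial, Fürst–Plattner) to set 8β-O and 9α-OH.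

**Step 9**
Reactants: 15 (3aR,4R,5S,6R,7S,7aS)-4-(tert-butyldimethylsilyloxy)-7-hydroxy-6-(hydroxymethyl)-6-methyl-5-(prop-1-en-2-yl)hexahydro-1-benzofuran-2(3H)-one
Product: 16 (3aR,4R,5S,6S,7S,7aS)-4-(tert-butyldimethylsilyloxy)-7-hydroxy-6-methyl-2-oxo-5-(prop-1-en-2-yl)octahydro-1-benzofuran-6-carbaldehyde
Conditions: TEMPO (cat.), PhI(OAc)2, CH2Cl2, rt
Reagents that add atoms: none
Why: Oxoammonium (TEMPO) oxidation should take the primary alcohol to the aldehyde selectively over the hindered axial secondary C9 alcohol, under non-basic conditions that avoid retro-aldol cleavage.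

**Step 10**
Reactants: 16 (3aR,4R,5S,6S,7S,7aS)-4-(tert-butyldimethylsilyloxy)-7-hydroxy-6-methyl-2-oxo-5-(prop-1-en-2-yl)octahydro-1-benzofuran-6-carbaldehyde
Product: 18 (3aR,4R,5S,6R,7S,7aS)-4-(tert-butyldimethylsilyloxy)-7-hydroxy-6-[(1R)-1-hydroxybut-3-en-1-yl]-6-methyl-5-(prop-1-en-2-yl)hexahydro-1-benzofuran-2(3H)-one, via borinate 17 (not isolated)
Conditions: (+)-Ipc2B(allyl) (excess), Et2O, −78 °C to rt; then pH 7 buffer, H2O2
Reagents that add atoms: (+)-B-allyldiisopinocampheylborane, C=CCB([C@H]1C[C@H]2C[C@@H]([C@@H]1C)C2(C)C)[C@H]1C[C@H]2C[C@@H]([C@@H]1C)C2(C)C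
Why: Brown asymmetric allylation through a chair-like six-membered transition state; the (+)-reagent, which gives (R)-carbinols from α-branched aldehydes, should set (R)-C1 (the future 1β-OH) by reagent control.

**Step 11**
Reactants: 18 (3aR,4R,5S,6R,7S,7aS)-4-(tert-butyldimethylsilyloxy)-7-hydroxy-6-[(1R)-1-hydroxybut-3-en-1-yl]-6-methyl-5-(prop-1-en-2-yl)hexahydro-1-benzofuran-2(3H)-one
Product: 19 6α-(tert-butyldimethylsilyloxy)-1β,9α-dihydroxy-13-nor-5αH-eudesm-3-en-12,8β-olide
Conditions: second-generation Grubbs catalyst (C46H65Cl2N2PRu, 5 mol %), CH2Cl2, 40 °C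
Reagents that add atoms: none
Why: Ring-closing metathesis of the allyl and isopropenyl arms, which are trans-diequatorial on ring B, should close ring A as the trans-fused cyclohexene with the trisubstituted C3=C4 bond.

**Step 12**
Reactants: 19 6α-(tert-butyldimethylsilyloxy)-1β,9α-dihydroxy-13-nor-5αH-eudesm-3-en-12,8β-olide
Product: 20 6α-(tert-butyldimethylsilyloxy)-1β,4β-epoxy-9α-hydroxy-13-nor-5αH-eudesman-12,8β-olide
Conditions: Co(salen) complex C36H52CoN2O2 [N,N′-bis(3,5-di-tert-butylsalicylidene)-1,2-cyclohexanediamine complex of divalent cobalt] (5 mol %), N-fluoro-2,4,6-trimethylpyridinium tetrafluoroborate, PhSiH3, PhCF3, 0 °C to rt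
Reagents that add atoms: none
Why: A cobalt hydride formed from the catalyst, silane and N–F oxidant transfers a hydrogen atom to C3 of the C3=C4 alkene (Markovnikov), the tertiary C4 radical is taken through an alkylcobalt species (tetravalent cobalt) to a C4 cation equivalent, and the 1β-hydroxyl captures it across ring A. The closest known reaction type is the Mukaiyama-type radical-polar crossover hydroalkoxylation of unactivated alkenols, with acid-mediated 1,4-cineole formation as the ionic relative. The single C4–O bond closes both oxolane rings of the 7-oxabicyclo[2.2.1]heptane (O–C1–C10–C5–C4 and O–C1–C2–C3–C4), each in a 5-exo mode at the exocyclic C4 electrophile, through the boat of ring A. The only new stereocentre, C4 (O β, methyl α), is fixed by the C1 tether, since the 1β-oxygen can reach only the β-lobe at C4. The step needs chemoselectivity for the C3=C4 alkene, secured because the lactone still lacks its C13 methylene and the axial 9α-hydroxyl on the opposite face cannot reach C4. It also needs kinetic, non-acidic conditions, because the product is a strained trans-fused ether that an equilibrating acid could reopen, while any alkene isomers formed by β-hydride loss re-enter the same cycle.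

**Step 13**
Reactants: 20 6α-(tert-butyldimethylsilyloxy)-1β,4β-epoxy-9α-hydroxy-13-nor-5αH-eudesman-12,8β-olide
Product: 23 6α-(tert-butyldimethylsilyloxy)-1β,4β-epoxy-9α-hydroxy-5αH-eudesm-11(13)-en-12,8β-olide, via Mannich base 21 (not isolated), via ammonium iodide 22 (not isolated)
Conditions: LDA (2.2 equiv), THF, −78 °C; CH2=NMe2+ I−, −78 °C to rt; then MeI, MeOH; then NaHCO3, CH2Cl2/H2O
Reagents that add atoms: N,N-dimethylmethyleneiminium iodide, C=[N+](C)C.[I-]
Why: α-Methylenation of the lactone by Mannich reaction of its enolate with Eschenmoser's salt, N-methylation and base-induced elimination; the C9 alkoxide formed by the second equivalent of base is inert because it is 1,3-trans to the lactone side chain.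

**Step 14**
Reactants: 23 6α-(tert-butyldimethylsilyloxy)-1β,4β-epoxy-9α-hydroxy-5αH-eudesm-11(13)-en-12,8β-olide
Product: 24 1β,4β-epoxy-6α,9α-dihydroxy-5αH-eudesm-11(13)-en-12,8β-olide
Conditions: HF·pyridine, pyridine, THF, 0 °C to rt
Reagents that add atoms: none
Why: Fluoride-driven desilylation under buffered, non-basic conditions should free the 6α-hydroxyl without oxa-Michael addition to the α-methylene lactone or relactonisation.

**Step 15**
Reactants: 24 1β,4β-epoxy-6α,9α-dihydroxy-5αH-eudesm-11(13)-en-12,8β-olide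
Product: 25 6α-angeloyloxy-1β,4β-epoxy-9α-hydroxy-5αH-eudesm-11(13)-en-12,8β-olide (CNP0328162.1)
Conditions: angelic acid, 2,4,6-trichlorobenzoyl chloride, Et3N, toluene, rt; then 24, 80 °C
Reagents that add atoms: angelic acid, C/C=C(/C)C(=O)O
Why: Yamaguchi-type mixed-anhydride esterification without a nucleophilic catalyst should keep the Z geometry, and the equatorial 6α-hydroxyl should react in preference to the axial 9α-hydroxyl next to the quaternary C10.

**Compound list**

1 | (S)-4-(tert-butyldimethylsilyloxy)cyclohex-2-en-1-one | O=C1C=C[C@@H](O[Si](C)(C)C(C)(C)C)CC1 | starting material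
2 | (S)-4-(tert-butyldimethylsilyloxy)-2-iodocyclohex-2-en-1-one | O=C1C(I)=C[C@@H](O[Si](C)(C)C(C)(C)C)CC1 | intermediate
3 | (S)-4-(tert-butyldimethylsilyloxy)-2-methylcyclohex-2-en-1-one | O=C1C(C)=C[C@@H](O[Si](C)(C)C(C)(C)C)CC1 | intermediate
4 | bromomagnesium enolate (C9–OMgBr, C9=C10) of the 1,4-adduct, 5β-isopropenyl, 6α-OTBS | Br[Mg]OC1=C(C)[C@H](C(C)=C)[C@@H](O[Si](C)(C)C(C)(C)C)CC1 | intermediate
5 | bromomagnesium alkoxide of (2R,3S,4S)-4-(tert-butyldimethylsilyloxy)-2-(hydroxymethyl)-2-methyl-3-(prop-1-en-2-yl)cyclohexan-1-one | O=C1CC[C@H](O[Si](C)(C)C(C)(C)C)[C@@H](C(C)=C)[C@]1(C)CO[Mg]Br | intermediate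
6 | (2R,3S,4S)-4-(tert-butyldimethylsilyloxy)-2-methyl-3-(prop-1-en-2-yl)-2-[(triethylsilyloxy)methyl]cyclohexan-1-one | O=C1CC[C@H](O[Si](C)(C)C(C)(C)C)[C@@H](C(C)=C)[C@]1(C)CO[Si](CC)(CC)CC | intermediate
7 | trimethylsilyl enol ether (C9–OSiMe3, C8=C9) of ketone 6 | C[Si](C)(C)OC1=CC[C@H](O[Si](C)(C)C(C)(C)C)[C@@H](C(C)=C)[C@]1(C)CO[Si](CC)(CC)CC | intermediate
8 | (4S,5S,6R)-4-(tert-butyldimethylsilyloxy)-6-methyl-5-(prop-1-en-2-yl)-6-[(triethylsilyloxy)methyl]cyclohex-2-en-1-one | O=C1C=C[C@H](O[Si](C)(C)C(C)(C)C)[C@@H](C(C)=C)[C@]1(C)CO[Si](CC)(CC)CC | intermediate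
9 | (1S,4S,5S,6R)-4-(tert-butyldimethylsilyloxy)-6-methyl-5-(prop-1-en-2-yl)-6-[(triethylsilyloxy)methyl]cyclohex-2-en-1-ol | O[C@H]1C=C[C@H](O[Si](C)(C)C(C)(C)C)[C@@H](C(C)=C)[C@]1(C)CO[Si](CC)(CC)CC | intermediate
10 | (1S,4S,5S,6R)-4-(tert-butyldimethylsilyloxy)-6-methyl-5-(prop-1-en-2-yl)-6-[(triethylsilyloxy)methyl]cyclohex-2-en-1-yl acetate | CC(=O)O[C@H]1C=C[C@H](O[Si](C)(C)C(C)(C)C)[C@@H](C(C)=C)[C@]1(C)CO[Si](CC)(CC)CC | intermediate
11 | trimethylsilyl ketene acetal of acetate 10 | C=C(O[Si](C)(C)C)O[C@H]1C=C[C@H](O[Si](C)(C)C(C)(C)C)[C@@H](C(C)=C)[C@]1(C)CO[Si](CC)(CC)CC | intermediate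
12 | trimethylsilyl ester of the rearranged acid, still carrying the triethylsilyl ether | C[Si](C)(C)OC(=O)C[C@@H]1C=C[C@@](C)(CO[Si](CC)(CC)CC)[C@H](C(C)=C)[C@H]1O[Si](C)(C)C(C)(C)C | intermediate
13 | 2-[(1R,4R,5S,6S)-6-(tert-butyldimethylsilyloxy)-4-(hydroxymethyl)-4-methyl-5-(prop-1-en-2-yl)cyclohex-2-en-1-yl]acetic acid | OC(=O)C[C@@H]1C=C[C@@](C)(CO)[C@H](C(C)=C)[C@H]1O[Si](C)(C)C(C)(C)C | intermediate
14 | 8α,9α-epoxide of acid 13 (epoxide anti to the CH2CO2H group and to the C10 methyl) | OC(=O)C[C@@H]1[C@H]2O[C@H]2[C@@](C)(CO)[C@H](C(C)=C)[C@H]1O[Si](C)(C)C(C)(C)C | intermediate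
15 | (3aR,4R,5S,6R,7S,7aS)-4-(tert-butyldimethylsilyloxy)-7-hydroxy-6-(hydroxymethyl)-6-methyl-5-(prop-1-en-2-yl)hexahydro-1-benzofuran-2(3H)-one | O=C1O[C@H]2[C@@H](C1)[C@H](O[Si](C)(C)C(C)(C)C)[C@@H](C(C)=C)[C@](C)(CO)[C@@H]2O | intermediate
16 | (3aR,4R,5S,6S,7S,7aS)-4-(tert-butyldimethylsilyloxy)-7-hydroxy-6-methyl-2-oxo-5-(prop-1-en-2-yl)octahydro-1-benzofuran-6-carbaldehyde | O=C1O[C@H]2[C@@H](C1)[C@H](O[Si](C)(C)C(C)(C)C)[C@@H](C(C)=C)[C@](C)(C=O)[C@@H]2O | intermediate
17 | B,B-diisopinocampheylborinic ester (B–O–C1) of alcohol 18 | O=C1O[C@H]2[C@@H](C1)[C@H](O[Si](C)(C)C(C)(C)C)[C@@H](C(C)=C)[C@](C)([C@H](OB([C@H]3C[C@H]4C[C@@H]([C@@H]3C)C4(C)C)[C@H]3C[C@H]4C[C@@H]([C@@H]3C)C4(C)C)CC=C)[C@@H]2O | intermediate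
18 | (3aR,4R,5S,6R,7S,7aS)-4-(tert-butyldimethylsilyloxy)-7-hydroxy-6-[(1R)-1-hydroxybut-3-en-1-yl]-6-methyl-5-(prop-1-en-2-yl)hexahydro-1-benzofuran-2(3H)-one | O=C1O[C@H]2[C@@H](C1)[C@H](O[Si](C)(C)C(C)(C)C)[C@@H](C(C)=C)[C@](C)([C@H](O)CC=C)[C@@H]2O | intermediate
19 | 6α-(tert-butyldimethylsilyloxy)-1β,9α-dihydroxy-13-nor-5αH-eudesm-3-en-12,8β-olide | O=C1O[C@H]2[C@@H](C1)[C@H](O[Si](C)(C)C(C)(C)C)[C@H]1C(C)=CC[C@@H](O)[C@]1(C)[C@@H]2O | intermediate
20 | 6α-(tert-butyldimethylsilyloxy)-1β,4β-epoxy-9α-hydroxy-13-nor-5αH-eudesman-12,8β-olide | O=C1O[C@H]2[C@@H](C1)[C@H](O[Si](C)(C)C(C)(C)C)[C@@H]1[C@@](C)([C@@H]2O)[C@H]2CC[C@]1(C)O2 | intermediate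
21 | 13-(dimethylamino)-11,13-dihydro derivative of 23 (CH2NMe2 on C11, cis to H-7) | CN(C)C[C@H]1C(=O)O[C@H]2[C@@H]1[C@H](O[Si](C)(C)C(C)(C)C)[C@@H]1[C@@](C)([C@@H]2O)[C@H]2CC[C@]1(C)O2 | intermediate
22 | trimethylammonium iodide of Mannich base 21 | C[N+](C)(C)C[C@H]1C(=O)O[C@H]2[C@@H]1[C@H](O[Si](C)(C)C(C)(C)C)[C@@H]1[C@@](C)([C@@H]2O)[C@H]2CC[C@]1(C)O2.[I-] | intermediate
23 | 6α-(tert-butyldimethylsilyloxy)-1β,4β-epoxy-9α-hydroxy-5αH-eudesm-11(13)-en-12,8β-olide | C=C1C(=O)O[C@H]2[C@@H]1[C@H](O[Si](C)(C)C(C)(C)C)[C@@H]1[C@@](C)([C@@H]2O)[C@H]2CC[C@]1(C)O2 | intermediate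
24 | 1β,4β-epoxy-6α,9α-dihydroxy-5αH-eudesm-11(13)-en-12,8β-olide | C=C1C(=O)O[C@H]2[C@@H]1[C@H](O)[C@@H]1[C@@](C)([C@@H]2O)[C@H]2CC[C@]1(C)O2 | intermediate
25 | 6α-angeloyloxy-1β,4β-epoxy-9α-hydroxy-5αH-eudesm-11(13)-en-12,8β-olide (CNP0328162.1) | C=C1C(=O)O[C@H]2[C@@H]1[C@H](OC(=O)/C(C)=C\C)[C@@H]1[C@@](C)([C@@H]2O)[C@H]2CC[C@]1(C)O2 | target

**Step count and risks**

Total step count: 15. Longest linear sequence: 15 steps (fully linear from 1).

Steps most likely to fail:

Step 12. The strain of the trans-fused oxabicycle may slow capture of the C4 cation equivalent by the 1β-hydroxyl, so that β-hydride loss to alkene isomers, fluoride capture at C4 or simple reduction take over. The fallback sets out from 19 and replaces the hydrogen-atom-transfer event by a halonium-driven anti addition. N-Iodosuccinimide in CH2Cl2 at 0 °C should form the iodonium ion on the α face of C3=C4, and the 1β-hydroxyl opens it at C4 to give 6α-(tert-butyldimethylsilyloxy)-1β,4β-epoxy-9α-hydroxy-3α-iodo-13-nor-5αH-eudesman-12,8β-olide F1. Radical deiodination (Bu3SnH, AIBN, toluene, 80 °C), possible here because the lactone is not yet α-methylenated, returns the route to 20.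

Step 8. Oxygen delivery may be poorly chemoselective (the isopropenyl group is bishomoallylic to the same hydroxyl) or may go to the wrong face, and the epoxide may then be opened by the wrong nucleophile. The fallback sets out from 13 and uses the carboxylate, not the hydroxyl, to select the alkene. Iodolactonisation (I2, NaHCO3, MeCN, 0 °C) should give, by trans-diaxial addition, the 9α-iodo-8β,12-lactone (3aR,4R,5S,6R,7S,7aS)-4-(tert-butyldimethylsilyloxy)-6-(hydroxymethyl)-7-iodo-6-methyl-5-(prop-1-en-2-yl)hexahydro-1-benzofuran-2(3H)-one F2. Radical oxygenation of the C–I bond (Bu3SnH, O2, toluene, then PPh3), in which O2 should enter C9 from the α face opposite the C10 methyl and the lactone oxygen, returns the route to 15.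

Step 15. The angelate may isomerise to the tiglate during activation, acylation of the hindered 6α-hydroxyl may be slow enough for the 9α-hydroxyl to compete, or base may cause relactonisation towards the 6,12-olide. The fallback sets out from 24 and builds the Z-alkene on the substrate instead of transferring it. Carbodiimide esterification (DIC, DMAP, CH2Cl2, 0 °C) with 2-[bis(2,2,2-trifluoroethoxy)phosphoryl]propanoic acid gives the 6α-O-[2-(bis(2,2,2-trifluoroethoxy)phosphoryl)propanoyl] ester of 24 F3 (mixture of epimers at the phosphonate carbon). A Still–Gennari olefination with acetaldehyde (KHMDS, 18-crown-6, THF, −78 °C) should then give the Z-alkene and return the route to 25.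

**Further compounds**

F1 | step 12 | 6α-(tert-butyldimethylsilyloxy)-1β,4β-epoxy-9α-hydroxy-3α-iodo-13-nor-5αH-eudesman-12,8β-olide | O=C1O[C@H]2[C@@H](C1)[C@H](O[Si](C)(C)C(C)(C)C)[C@@H]1[C@@](C)([C@@H]2O)[C@H]2C[C@@H](I)[C@]1(C)O2
F2 | step 8 | (3aR,4R,5S,6R,7S,7aS)-4-(tert-butyldimethylsilyloxy)-6-(hydroxymethyl)-7-iodo-6-methyl-5-(prop-1-en-2-yl)hexahydro-1-benzofuran-2(3H)-one | O=C1O[C@H]2[C@@H](C1)[C@H](O[Si](C)(C)C(C)(C)C)[C@@H](C(C)=C)[C@](C)(CO)[C@@H]2I
F3 | step 15 | 6α-O-[2-(bis(2,2,2-trifluoroethoxy)phosphoryl)propanoyl] ester of 24 | C=C1C(=O)O[C@H]2[C@@H]1[C@H](OC(=O)C(C)P(=O)(OCC(F)(F)F)OCC(F)(F)F)[C@@H]1[C@@](C)([C@@H]2O)[C@H]2CC[C@]1(C)O2
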